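All runs were generated by integration with made-up constants; the scatter is artificial.

35 % of the substrate was what I read in the theta run after 8.00 min, and my substrate estimate for west grew from that one reading.

in all of them: substrate 20 mM

| run | partner | remark | time |
|---|---|---|---|
| theta | 30 mM | run made earlier |  |
| epsilon | 58 mM | run made earlier |  |
| west | 24.0 mM |  | 10 min |
| north-east | 48.0 mM |  | 10 min |

| run | time / min | mono adduct / % | side product / % | substrate / % | double product / % |
|---|---|---|---|---|---|
| theta | 0.833 | 12 | 1 | 88 | 0 |
| theta | 2.50 | 20 | 6 | 67 | 6 |
| theta | 5.00 | 19 | 12 | 47 | 11 |
| theta | 8.00 | 15 | 24 | 35 | 22 |
| epsilon | 0.833 | 18 | 2 | 74 | 3 |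
| epsilon | 2.50 | 27 | 8 | 43 | 19 |
| epsilon | 5.00 | 18 | 13 | 24 | 36 |
| epsilon | 8.00 | 12 | 16 | 15 | 49 |

(readings scatter by 1.5 percentage points)

- which of these there is most of at the end, counted by the substrate in it, west (side product / substrate / double product / mono adduct)
- which of these there is most of at the end, counted by the substrate in it, north-east (side product / substrate / double product / mono adduct)
- how much there is at the end of the one of these that leads, in percent of the substrate charged: west
- how much there is at the end of the one of these that leads, in percent of the substrate charged: north-east

- in percentages every species weighs as the substrate in it: one side product counts as two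

In west the substrate was charged in the smaller amount, so I wrote its balance: what it kept, and how the remainder was shared. I defined κ as the decay constant of the substrate over a whole run, minus the logarithm of the fraction left divided by the time, divided again by the partner charged. Theta gave 4.37 M⁻¹ min⁻¹. Epsilon, with twice the partner, gave 4.09 M⁻¹ min⁻¹, and I kept theta's value for west and epsilon's for north-east, each resting on readings with a scatter of 1.5 percentage points.

The first reading of theta parted from them: it gave 5.12 M⁻¹ min⁻¹, which would leave 29.3 % in west. That one cheated. Counting one partner in mono adduct and side product and two in double product, theta held about half of its partner at its last reading, so the constant from theta's first reading overstated its whole run.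

With the whole-run κ, I expected 35.0 % of substrate in west, ahead of anything theta's largest product suggested, 24 % of side product. For north-east I expected 14.1 %. Interpolating in partner the share of lost substrate found as double product gave me 42.2 % of double product.

The forecast named substrate at 35 % in west and double product at 50 % in north-east, saying “Double product clearly leads”; its north-east figure stood above mine.

West gave substrate at 34.6 %, and north-east gave double product at 44.0 %.

    substrate + partner → mono adduct (k = 5.55 M⁻¹ min⁻¹)
    mono adduct → decomposed reagent (k = 0.0646 min⁻¹)
    partner + mono adduct → double product (k = 7.71 M⁻¹ min⁻¹)
    substrate + mono adduct → side product (k = 7.20 M⁻¹ min⁻¹)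

The west result returns κ as 4.42 M⁻¹ min⁻¹, beside my 4.37 M⁻¹ min⁻¹ from theta. At 2.75 min in west, the step from substrate and partner used substrate 4.1 times as fast as the step to side product, so at that moment most of the decay that κ measures was that first step. For west left until 25 min, κ gives 7.25 %. The computed flask holds 15.5 %, with partner at 22.7 % of its charge.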